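## Structural features

The target is a daucane-type diester built on a hydroazulene: a cycloheptene (ring A, Ca–Cb=Cc–Cd–Ce–Cf–Cg) trans-fused through the Cf–Cg bond to a cyclopentane (ring B, Cg–Ch–Ci–Cj–Cf). Its five stereocentres form one continuous array: the quaternary, methyl-bearing Cg lies between the allylic carbinol Ca and the ring-fusion methine Cf, and Cf is flanked by the acyloxy carbon Ce and the fully substituted carbinol Cj (hydroxyl and isopropyl). The Cg methyl, the Cj hydroxyl and the Ca oxygen lie on one face; the Cf hydrogen and the Ce oxygen lie on the other. The fragile groups are the angelate (Z to E isomerisation under base, heat or nucleophilic catalysts), the allylic C–O bond at Ca, the tertiary alcohol (dehydration) and the free phenol beside an aryl ester. In addition, whenever Ca is a carbonyl, an ester at Ce becomes a leaving group for vinylogous elimination through Cd. The real difficulty is a seven-membered ring that carries a trisubstituted alkene next to a neopentyl oxygenated carbon, joined to a congested Cg/Cf/Cj triad, together with the order of the two esterifications. The key step uses the fact that Cb is the only unsubstituted carbon of ring A and lies between the oxygenated Ca and the methyl-bearing Cc. Removing Cb leaves a cyclohexanone (Ca, Cc, Cd, Ce, Cf, Cg) whose Ca carbonyl has the quaternary Cg on one side and can therefore enolise only toward Cc, so inserting one carbon into the Ca–Cc bond is regiochemically unambiguous.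

## Logic of the disconnections

**25 to 24 to 22 + 23.** The phenol O–H is masked and the Ce–O acyl bond is cut. The aryl ester is placed last because it cannot pass through the enolate chemistry or through the stage at which Ca is a ketone. This removes seven carbons and exposes the diol 22. The forward steps must acylate the secondary Ce hydroxyl beside the free tertiary Cj hydroxyl, and must unmask the phenol without touching two other esters or the Z alkene.

**22 to 21 to 19 + 20.** The Ce and Cj oxygens are tied back into one cyclic silicon group and the Ca–O acyl bond is cut. The angelate is installed while 19 has a single free hydroxyl, so no selectivity among hydroxyls is needed. The forward step must acylate a neopentyl allylic alcohol without Z to E isomerisation.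

**19 to 18.** The Ca–H bond is cut, which removes the Ca stereocentre and gives the conjugated ketone. The forward reduction must be 1,2-selective and must deliver hydride to the face away from the Cg methyl.

**18 to 14 + 15.** Ca–Cb and Cb–Cc are cut and Ca–Cc is rejoined. Ring A contracts to a six-membered ring and the seven-membered ring problem becomes cyclohexanone chemistry with the alkene position already encoded. The forward step needs the enol ether on the Cc side only, cleavage of the internal cyclopropane bond, and an oxygen substituent at Ce that cannot leave. For this reason the Ce and Cj oxygens are carried as one di-tert-butylsilylene rather than as two different trialkylsilyl ethers. A single fluoride step then frees both, no orthogonal removal is needed, and no triethylsilyl ether is exposed to the iron Lewis acid.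

**14 to 13 to 12.** The O–Si bond and then the Cc–CH3 bond are cut. Both steps are enolate chemistry at the only enolisable position of 12. The methylation must stop at one methyl group; its stereochemistry is irrelevant.

**12 to 11 to 10.** The Ca carbonyl is returned to the alcohol and the silylene is opened to the triol. The 1,3-relationship of the Ce and Cj oxygens lets one reagent protect both and leave the Ca hydroxyl free, so Ca needs no protecting group of its own. The demand is site selectivity of the silylation.

**10 to 8.** The Ce–O and Cf–H bonds are cut (retro-hydroboration). Two stereocentres disappear and a trisubstituted alkene appears. The forward step must put boron on Ce and must approach from the face opposite the Cg methyl, which gives the trans fusion.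

**8 to 7.** The Cf–Cj bond is cut, which opens ring B and removes the Cj stereocentre. The forward step needs an alkenyl nucleophile at Cf that adds to a hindered ketone with the isopropyl group directed away from the Cg methyl.

**7 to 5 to 4 (through 6).** The enol C–O bond is cut back to the ring ketone. In 5 the side-chain carbonyl and the Ca hydroxyl are tied together as a cyclic mixed ketal. The ring carbonyl is then the only enolisable ketone, and neither retro-aldol cleavage nor a bridged aldol reaction can intervene. The ketal must form only at the side-chain ketone and must fall off in the acidic quench.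

**4 to 3.** The Ca–H bond is cut, which restores the symmetry of the dione. Cg is the one stereocentre that is not set by relay from another, and it is created here by a choice between two enantiotopic carbonyls. The forward step must be selective for one carbonyl group and one face, and must leave the side-chain ketone alone.

**3 to 1 + 2.** The Cg–Ch bond is cut (retro-Michael), giving two cheap materials that together hold 13 of the 15 skeletal carbons.

## Other disconnections considered

**Alternative 1:** The cut is through Cj–Cf and O–Ce, taking the cyclopentane-fused isoxazoline A1 back to the acyclic aldoxime A2.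
- Forward key step: NaOCl turns A2 into its nitrile oxide, which adds across the E alkene Cf=Ce. This closes ring B and a temporary isoxazoline; N–O cleavage (Mo(CO)6) would later release a Cj ketone and the Ce hydroxyl.
- In favour: the cycloaddition is suprafacial, so the E geometry is translated without ambiguity into the anti relation of the Cf and Ce hydrogens. Ca is configured before any ring exists, and no organometallic reagent is needed.
- Against: A2 must already carry the quaternary Cg and Ca in an open chain. The ring-fusion sense (Cf against the Cg methyl) rests only on the difference between a methyl group and the Ca branch. Cj must still be set by adding an isopropyl nucleophile to a beta-hydroxy ketone that can undergo retro-aldol cleavage. Ring A would have to be closed late, for example by metathesis with the second-generation Grubbs catalyst to a trisubstituted alkene beside a neopentyl ether.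
- Comparison: on structure, this plan is the better one for the Ce/Cf relationship (stereospecific rather than face-selective) and the equal of the chosen plan for Cj, since both rely on approach anti to the Cg methyl. On mechanism, a concerted cycloaddition avoids the radical and Lewis-acid conditions of the chosen key step. The chosen plan, however, makes the seven-membered ring from an existing ring instead of closing it end to end. On step economy the chosen plan should be shorter, because A2 needs its own multi-step asymmetric synthesis.

**Alternative 2:** The cut is through Cg–CH3 and Cf–Ce, taking the ring B cyclopentanone A3 back to the enone A4 and the aldehyde A5.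
- Forward key step: Cu(OTf)2 with a chiral phosphoramidite catalyses conjugate addition of AlMe3 to A4. The aluminium enolate, activated with MeLi, is trapped by A5 to give A3.
- In favour: a catalytic enantioselective step creates the quaternary Cg and, in the same flask, Cf and Ce.
- Against: beta,beta-disubstituted cyclopentenones are reluctant acceptors. A5 is enolisable and drifts easily to the conjugated enal. The configuration at the exocyclic Ce is less predictable than that of the ring centres. No ring is closed, so ring A must still be built from the CH2O arm and the isopropenyl group, and Cj must take an isopropyl group beside a beta-hydroxyl.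
- Comparison: on structure, this plan is better in stereocentres made per step (three in one operation against three separate events in the chosen plan) and equal in relying on a catalytic asymmetric step for Cg. On mechanism, it postpones the difficult medium-ring closure, which the chosen plan avoids altogether. On step economy the two are comparable on paper.

**Alternative 3:** The cut is through Cf–Cg and Cb–Ca at once, taking the bicyclo[5.3.0]decene A6 back to the tethered allene–vinylcyclopropane A7.
- Forward key step: [Rh(CO)2Cl]2 joins the siloxy-vinylcyclopropane (Cf=Ce with cyclopropane Cd–Cc–Cb) to the internal allene bond Cg=Ca in a (5+2) cycloaddition.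
- In favour: both rings and the quaternary Cg are formed in one catalytic step from a substrate whose only stereocentre is Cj. In ring construction this is better than the chosen plan.
- Against: A6 as drawn is cis-fused. Its Cf hydrogen is on the same face as the Cg methyl, whereas the target has them on opposite faces. A6 is therefore not a direct precursor of the target's ring fusion. Cf would have to be inverted by equilibration next to a Ce ketone, and a preference for the trans fusion there is not assured. Further repairs are needed: Ca is a methylene that must be cleaved to a ketone and reduced; the Cb=Cc alkene must be reintroduced, which destroys the Cc stereocentre just made; and the Ce ketone must be reduced to the equatorial alcohol against the axial methyl.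
- Comparison: on structure, the plan wins on bond construction but loses on configuration and oxidation level. On mechanism, the metallacycle pathway delivers the cis fusion by its nature, while the chosen plan sets the trans fusion directly by hydroboration. On step economy the repairs should cancel the early gain, so the two are at best equal.

Key step: step 11

Assumption: the (R,R) enantiomer of the TsDPEN ruthenium catalyst is taken to give the 3R carbinol of 4, with the quaternary carbon playing the part of the aryl group in the usual model; if the sense is the opposite, the (S,S) catalyst is used with no other change.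

## Route

Step 1
Reactants: 1 2-methylcyclohexane-1,3-dione; 2 4-methylpent-1-en-3-one
Product: 3 2-methyl-2-(4-methyl-3-oxopentyl)cyclohexane-1,3-dione
Conditions: Et3N (cat.), MeCN, rt
Reagents that add atoms: none
Why: Base-catalysed Michael addition of the acidic C2–H of the dione to the vinyl ketone; the adduct has no acidic hydrogen left between the ring carbonyls, so the reaction should stop at the prochiral triketone.

Step 2
Reactants: 3 2-methyl-2-(4-methyl-3-oxopentyl)cyclohexane-1,3-dione
Product: 4 (2R,3R)-3-hydroxy-2-methyl-2-(4-methyl-3-oxopentyl)cyclohexan-1-one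
Conditions: RuCl(p-cymene)[(R,R)-TsDPEN] (1 mol%), HCO2H/Et3N (5:2), CH2Cl2, rt
Reagents that add atoms: none
Why: Noyori-type asymmetric transfer hydrogenation desymmetrises the 2,2-disubstituted 1,3-dione: the catalyst fixes the carbinol configuration and hydride enters from the methyl face, anti to the longer chain, so the choice between the two carbonyls, and with it Cg, follows. The hindered, unactivated isopropyl ketone and the less activated hydroxy ketone product should react far more slowly. Any minor diastereomer is removed here, because it would become the enantiomer once Ca is oxidised.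

Step 3
Reactants: 4 (2R,3R)-3-hydroxy-2-methyl-2-(4-methyl-3-oxopentyl)cyclohexan-1-one
Product: 5 (4aR,8aR)-2-methoxy-4a-methyl-2-(propan-2-yl)octahydro-5H-chromen-5-one (cis-fused cyclic mixed methyl ketal, either configuration at C2)
Conditions: MeOH, PPTS (cat.), 4 Å MS, rt
Reagents that add atoms: methanol, CO
Why: Acid-catalysed ketalisation of a delta-hydroxy ketone: the Ca hydroxyl closes onto the side-chain carbonyl to give a six-membered mixed ketal, which masks both groups in one operation. The neopentyl ring ketone has no such internal partner and should stay free; the anomeric centre is lost again in step 4.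

Step 4
Reactants: 5 (4aR,8aR)-2-methoxy-4a-methyl-2-(propan-2-yl)octahydro-5H-chromen-5-one
Product: 7 (5R,6R)-5-hydroxy-6-methyl-6-(4-methyl-3-oxopentyl)cyclohex-1-en-1-yl trifluoromethanesulfonate, via enol triflate ketal 6 (not isolated)
Conditions: KN(SiMe3)2, THF, −78 °C; PhNTf2, −78 → 0 °C; then 1 M HCl, rt
Reagents that add atoms: N-phenylbis(trifluoromethanesulfonimide), O=S(=O)(N(c1ccccc1)S(=O)(=O)C(F)(F)F)C(F)(F)F; water, O
Why: Kinetic enolate formation and O-triflation can occur only at Ce, because Cg is quaternary and the other ketone is masked, and with no free alkoxide or second carbonyl neither retro-aldol nor bridged aldol reaction is possible. The acidic quench hydrolyses the mixed ketal, and enol triflates are stable to aqueous acid.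

Step 5
Reactants: 7 (5R,6R)-5-hydroxy-6-methyl-6-(4-methyl-3-oxopentyl)cyclohex-1-en-1-yl trifluoromethanesulfonate
Product: 8 (3R,7R,7aS)-7a-methyl-3-(propan-2-yl)-2,3,5,6,7,7a-hexahydro-1H-indene-3,7-diol
Conditions: CrCl2 (6 equiv), NiCl2 (5 mol%), DMF, rt → 50 °C
Reagents that add atoms: none
Why: Intramolecular Nozaki–Hiyama–Kishi reaction: zerovalent nickel inserts into the C–OTf bond, the alkenyl group passes to trivalent chromium, and this adds to the tethered ketone in a 5-exo closure of ring B; free hydroxyl groups are tolerated. In the closing transition state the carbonyl oxygen points toward chromium and the isopropyl group takes the pseudoaxial site on the face away from the axial Cg methyl, so the new hydroxyl should end up syn to that methyl (3R).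

Step 6
Reactants: 8 (3R,7R,7aS)-7a-methyl-3-(propan-2-yl)-2,3,5,6,7,7a-hexahydro-1H-indene-3,7-diol
Product: 10 (3R,3aS,4S,7R,7aS)-7a-methyl-3-(propan-2-yl)octahydro-1H-indene-3,4,7-triol, via alkylborane 9 (not isolated)
Conditions: BH3·THF (4 equiv), THF, 0 °C → rt; then NaOH, H2O2, 0 °C → rt
Reagents that add atoms: hydrogen peroxide, OO
Why: Hydroboration–oxidation: H and B add syn to the trisubstituted alkene with boron on the less substituted Ce, and oxidation replaces boron by oxygen with retention. Approach from the face opposite the axial angular methyl, as with steroidal 5-enes, should give the Cf hydrogen trans to the Cg methyl and the Ce hydroxyl on the same face as that hydrogen.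

Step 7
Reactants: 10 (3R,3aS,4S,7R,7aS)-7a-methyl-3-(propan-2-yl)octahydro-1H-indene-3,4,7-triol
Product: 11 (3R,3aS,4S,7R,7aS)-3,4-[(di-tert-butylsilanediyl)bis(oxy)]-7a-methyl-3-(propan-2-yl)octahydro-1H-inden-7-ol
Conditions: tBu2Si(OTf)2 (1.05 equiv), 2,6-lutidine, CH2Cl2, −40 → 0 °C
Reagents that add atoms: di-tert-butylsilyl bis(trifluoromethanesulfonate), CC(C)(C)[Si](OS(=O)(=O)C(F)(F)F)(OS(=O)(=O)C(F)(F)F)C(C)(C)C
Why: Cyclic silylene formation on a 1,3-diol: the bulky reagent should silylate the equatorial Ce hydroxyl first and then close a six-membered ring onto the tertiary Cj hydroxyl. The axial, neopentyl Ca hydroxyl has no 1,3-partner and should stay free.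

Step 8
Reactants: 11 (3R,3aS,4S,7R,7aS)-3,4-[(di-tert-butylsilanediyl)bis(oxy)]-7a-methyl-3-(propan-2-yl)octahydro-1H-inden-7-ol
Product: 12 (3R,3aS,4S,7aS)-3,4-[(di-tert-butylsilanediyl)bis(oxy)]-7a-methyl-3-(propan-2-yl)octahydro-7H-inden-7-one
Conditions: Dess–Martin periodinane, NaHCO3, CH2Cl2, rt
Reagents that add atoms: none
Why: Dess–Martin oxidation of the only free (secondary) alcohol; the carbon next to the new carbonyl on the ring-fusion side is quaternary, so nothing can epimerise.

Step 9
Reactants: 12 (3R,3aS,4S,7aS)-3,4-[(di-tert-butylsilanediyl)bis(oxy)]-7a-methyl-3-(propan-2-yl)octahydro-7H-inden-7-one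
Product: 13 (3R,3aS,4S,7aS)-3,4-[(di-tert-butylsilanediyl)bis(oxy)]-6,7a-dimethyl-3-(propan-2-yl)octahydro-7H-inden-7-one (either configuration at C6)
Conditions: LiN(iPr)2, THF, −78 °C; MeI, −78 → −20 °C
Reagents that add atoms: iodomethane, CI
Why: Enolate alkylation: the lithium enolate can form only toward Cc and is C-methylated. The configuration of the new centre is irrelevant because Cc becomes sp2 in step 10.

Step 10
Reactants: 13 (3R,3aS,4S,7aS)-3,4-[(di-tert-butylsilanediyl)bis(oxy)]-6,7a-dimethyl-3-(propan-2-yl)octahydro-7H-inden-7-one
Product: 14 7-trimethylsilyl enol ether of 13 (C6=C7 double bond; 3R,3aS,4S,7aS)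
Conditions: Me3SiOTf, Et3N, CH2Cl2, 0 °C → rt
Reagents that add atoms: trimethylsilyl trifluoromethanesulfonate, C[Si](C)(C)OS(=O)(=O)C(F)(F)F
Why: Soft enolisation and O-silylation give the only possible, tetrasubstituted Ca=Cc silyl enol ether; the silylene is inert to these conditions.

Step 11
Reactants: 14 7-trimethylsilyl enol ether of 13; 15 diiodomethane
Product: 18 (3R,3aS,4S,8aS)-3,4-[(di-tert-butylsilanediyl)bis(oxy)]-6,8a-dimethyl-3-(propan-2-yl)-2,3,3a,4,5,8a-hexahydroazulen-8(1H)-one, via siloxycyclopropane 16 (not isolated), via chloro ketone 17 (not isolated)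
Conditions: Et2Zn, CH2I2, CH2Cl2, 0 °C → rt; then FeCl3, pyridine, DMF, 0 °C → rt; then NaOAc, MeOH, 65 °C
Reagents that add atoms: none
Why: The zinc carbenoid EtZnCH2I (Furukawa variant of the Simmons–Smith reaction) adds to the electron-rich tetrasubstituted enol ether and gives the siloxycyclopropane 16, forming Ca–Cb and Cb–Cc. Trivalent iron (FeCl3) then takes one electron from 16; loss of the silyl group as Me3SiCl leaves a cyclopropoxy radical whose internal Ca–Cc bond breaks, because this relieves the strain, restores the Ca carbonyl and gives a tertiary radical at Cc, whereas breaking the external bond would give a primary radical. Chlorine-atom transfer from a second FeCl3 traps the radical as the tertiary chloride 17, and NaOAc removes HCl by an E1cB path through the Ca enolate, which can place the double bond only between Cb and Cc. The closest known reaction is the Ito–Saegusa enlargement of cyclohexanone silyl enol ethers to cyclohept-2-enones. Ring A is closed by ring expansion, a (2+1) addition followed by fragmentation of the shared bond, and not by an end-to-end cyclisation, so the entropic cost of a direct seven-membered closure is avoided. No stereocentre of 18 is made here: the two cyclopropane carbons lose their configuration again, and Ce, Cf, Cg and Cj are remote from the radical and from the enolate. The selectivities needed are the position of the enol ether, secured by the quaternary Cg; the direction of ring opening, secured by the Cc methyl; and survival of the Ce oxygen in the basic elimination, secured by keeping it as a silicon ether, a poor leaving group for vinylogous elimination through Cd.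

Step 12
Reactants: 18 (3R,3aS,4S,8aS)-3,4-[(di-tert-butylsilanediyl)bis(oxy)]-6,8a-dimethyl-3-(propan-2-yl)-2,3,3a,4,5,8a-hexahydroazulen-8(1H)-one
Product: 19 (3R,3aS,4S,8S,8aS)-3,4-[(di-tert-butylsilanediyl)bis(oxy)]-6,8a-dimethyl-3-(propan-2-yl)-1,2,3,3a,4,5,8,8a-octahydroazulen-8-ol
Conditions: NaBH4, CeCl3·7H2O, MeOH, −78 → −20 °C
Reagents that add atoms: none
Why: Luche reduction gives clean 1,2-addition to the enone. Hydride should approach from the face opposite the axial Cg methyl, as in hydride reductions of ketones flanked by an angular methyl (12- and 17-oxo steroids), which puts the new hydroxyl syn to the methyl (8S).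

Step 13
Reactants: 19 (3R,3aS,4S,8S,8aS)-3,4-[(di-tert-butylsilanediyl)bis(oxy)]-6,8a-dimethyl-3-(propan-2-yl)-1,2,3,3a,4,5,8,8a-octahydroazulen-8-ol; 20 (2Z)-2-methylbut-2-enoic anhydride (angelic anhydride)
Product: 21 (3R,3aS,4S,8S,8aS)-3,4-[(di-tert-butylsilanediyl)bis(oxy)]-6,8a-dimethyl-3-(propan-2-yl)-1,2,3,3a,4,5,8,8a-octahydroazulen-8-yl (2Z)-2-methylbut-2-enoate
Conditions: LiN(SiMe3)2 (1.05 equiv), THF, −78 °C; then angelic anhydride, −78 → 0 °C
Reagents that add atoms: none
Why: Acylation of the preformed lithium alkoxide by the symmetrical anhydride needs no nucleophilic catalyst, which avoids the addition–elimination path that turns angelates into tiglates. The substrate has only one hydroxyl, and the Ca configuration is untouched because the C–O bond is not broken.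

Step 14
Reactants: 21 (3R,3aS,4S,8S,8aS)-3,4-[(di-tert-butylsilanediyl)bis(oxy)]-6,8a-dimethyl-3-(propan-2-yl)-1,2,3,3a,4,5,8,8a-octahydroazulen-8-yl (2Z)-2-methylbut-2-enoate
Product: 22 (3R,3aS,4S,8S,8aS)-3,4-dihydroxy-6,8a-dimethyl-3-(propan-2-yl)-1,2,3,3a,4,5,8,8a-octahydroazulen-8-yl (2Z)-2-methylbut-2-enoate
Conditions: HF·pyridine, pyridine, THF, 0 °C → rt
Reagents that add atoms: none
Why: Fluoride-mediated desilylation cleaves both Si–O bonds of the silylene in one operation; the pyridine-buffered medium should spare the allylic angelate and the tertiary alcohol.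

Step 15
Reactants: 22 (3R,3aS,4S,8S,8aS)-3,4-dihydroxy-6,8a-dimethyl-3-(propan-2-yl)-1,2,3,3a,4,5,8,8a-octahydroazulen-8-yl (2Z)-2-methylbut-2-enoate; 23 4-(acetyloxy)benzoyl chloride
Product: 24 (3R,3aS,4S,8S,8aS)-3-hydroxy-6,8a-dimethyl-8-{[(2Z)-2-methylbut-2-enoyl]oxy}-3-(propan-2-yl)-1,2,3,3a,4,5,8,8a-octahydroazulen-4-yl 4-(acetyloxy)benzoate
Conditions: pyridine, DMAP (cat.), CH2Cl2, 0 °C → rt
Reagents that add atoms: none
Why: Acylation with an acid chloride: only the secondary Ce hydroxyl should react, because the tertiary Cj hydroxyl is inert under these conditions. The phenol is carried as its acetate so that the acid chloride cannot condense with itself, and an existing angelate ester is not isomerised by catalytic DMAP at room temperature.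

Step 16
Reactants: 24 (3R,3aS,4S,8S,8aS)-3-hydroxy-6,8a-dimethyl-8-{[(2Z)-2-methylbut-2-enoyl]oxy}-3-(propan-2-yl)-1,2,3,3a,4,5,8,8a-octahydroazulen-4-yl 4-(acetyloxy)benzoate
Product: 25 (3R,3aS,4S,8S,8aS)-3-hydroxy-6,8a-dimethyl-8-{[(2Z)-2-methylbut-2-enoyl]oxy}-3-(propan-2-yl)-1,2,3,3a,4,5,8,8a-octahydroazulen-4-yl 4-hydroxybenzoate
Conditions: NH4OAc, MeOH/H2O (4:1), rt
Reagents that add atoms: none
Why: Chemoselective methanolysis of the aryl acetate, which is a far better acyl donor (phenoxide leaving group activated by the para ester) than the hindered alkyl angelate and benzoate. The neutral conditions should leave the Z alkene and the tertiary alcohol alone.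

## Compound list

1 | 2-methylcyclohexane-1,3-dione | CC1C(=O)CCCC1=O | starting material
2 | 4-methylpent-1-en-3-one | C=CC(=O)C(C)C | starting material
3 | 2-methyl-2-(4-methyl-3-oxopentyl)cyclohexane-1,3-dione | CC(C)C(=O)CCC1(C)C(=O)CCCC1=O | intermediate
4 | (2R,3R)-3-hydroxy-2-methyl-2-(4-methyl-3-oxopentyl)cyclohexan-1-one (hydroxyl cis to the side chain; in equilibrium with its cyclic hemiketal) | C[C@]1(CCC(=O)C(C)C)C(=O)CCC[C@H]1O | intermediate
5 | (4aR,8aR)-2-methoxy-4a-methyl-2-(propan-2-yl)octahydro-5H-chromen-5-one (either configuration at C2) | COC1(C(C)C)CC[C@@]2(C)C(=O)CCC[C@H]2O1 | intermediate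
6 | (4aR,8aR)-2-methoxy-4a-methyl-2-(propan-2-yl)-3,4,4a,7,8,8a-hexahydro-2H-chromen-5-yl trifluoromethanesulfonate | COC1(C(C)C)CC[C@@]2(C)C(OS(=O)(=O)C(F)(F)F)=CCC[C@H]2O1 | intermediate (not isolated)
7 | (5R,6R)-5-hydroxy-6-methyl-6-(4-methyl-3-oxopentyl)cyclohex-1-en-1-yl trifluoromethanesulfonate | CC(C)C(=O)CC[C@@]1(C)C(OS(=O)(=O)C(F)(F)F)=CCC[C@H]1O | intermediate
8 | (3R,7R,7aS)-7a-methyl-3-(propan-2-yl)-2,3,5,6,7,7a-hexahydro-1H-indene-3,7-diol | O[C@@H]1CCC=C2[C@]1(C)CC[C@@]2(O)C(C)C | intermediate
9 | 4-boranyl-7a-methyl-3-(propan-2-yl)octahydro-1H-indene-3,7-diol, boron and the C3a hydrogen both anti to the angular methyl (idealised as the monoalkylborane; the hydroxyls are borate esters in the flask) | O[C@@H]1CC[C@H](B)[C@@H]2[C@]1(C)CC[C@@]2(O)C(C)C | intermediate (not isolated)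
10 | (3R,3aS,4S,7R,7aS)-7a-methyl-3-(propan-2-yl)octahydro-1H-indene-3,4,7-triol | O[C@@H]1CC[C@H](O)[C@@H]2[C@]1(C)CC[C@@]2(O)C(C)C | intermediate
11 | (3R,3aS,4S,7R,7aS)-3,4-[(di-tert-butylsilanediyl)bis(oxy)]-7a-methyl-3-(propan-2-yl)octahydro-1H-inden-7-ol | O[C@@H]1CC[C@@H]2O[Si](C(C)(C)C)(C(C)(C)C)O[C@@]3(C(C)C)CC[C@@]1(C)[C@@H]23 | intermediate
12 | (3R,3aS,4S,7aS)-3,4-[(di-tert-butylsilanediyl)bis(oxy)]-7a-methyl-3-(propan-2-yl)octahydro-7H-inden-7-one | O=C1CC[C@@H]2O[Si](C(C)(C)C)(C(C)(C)C)O[C@@]3(C(C)C)CC[C@@]1(C)[C@@H]23 | intermediate
13 | (3R,3aS,4S,7aS)-3,4-[(di-tert-butylsilanediyl)bis(oxy)]-6,7a-dimethyl-3-(propan-2-yl)octahydro-7H-inden-7-one (either configuration at C6) | O=C1C(C)C[C@@H]2O[Si](C(C)(C)C)(C(C)(C)C)O[C@@]3(C(C)C)CC[C@@]1(C)[C@@H]23 | intermediate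
14 | 7-trimethylsilyl enol ether of 13 (trans-hydrindane, C6=C7) | C[Si](C)(C)OC1=C(C)C[C@@H]2O[Si](C(C)(C)C)(C(C)(C)C)O[C@@]3(C(C)C)CC[C@@]1(C)[C@@H]23 | intermediate
15 | diiodomethane | ICI | starting material
16 | siloxycyclopropane: CH2 bridging Ca (OSiMe3) and Cc (CH3) of 14 (either face) | C[Si](C)(C)OC14CC4(C)C[C@@H]2O[Si](C(C)(C)C)(C(C)(C)C)O[C@@]3(C(C)C)CC[C@@]1(C)[C@@H]23 | intermediate (not isolated)
17 | ring-enlarged beta-chloro ketone: 6-chloro-6,8a-dimethyl octahydroazulen-8-one carrying the silylene (either configuration at C6) | O=C1CC(C)(Cl)C[C@@H]2O[Si](C(C)(C)C)(C(C)(C)C)O[C@@]3(C(C)C)CC[C@@]1(C)[C@@H]23 | intermediate (not isolated)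
18 | (3R,3aS,4S,8aS)-3,4-[(di-tert-butylsilanediyl)bis(oxy)]-6,8a-dimethyl-3-(propan-2-yl)-2,3,3a,4,5,8a-hexahydroazulen-8(1H)-one | O=C1C=C(C)C[C@@H]2O[Si](C(C)(C)C)(C(C)(C)C)O[C@@]3(C(C)C)CC[C@@]1(C)[C@@H]23 | intermediate
19 | (3R,3aS,4S,8S,8aS)-3,4-[(di-tert-butylsilanediyl)bis(oxy)]-6,8a-dimethyl-3-(propan-2-yl)-1,2,3,3a,4,5,8,8a-octahydroazulen-8-ol | O[C@H]1C=C(C)C[C@@H]2O[Si](C(C)(C)C)(C(C)(C)C)O[C@@]3(C(C)C)CC[C@@]1(C)[C@@H]23 | intermediate
20 | (2Z)-2-methylbut-2-enoic anhydride (angelic anhydride) | C/C=C(/C)C(=O)OC(=O)/C(C)=C\C | starting material
21 | (2Z)-2-methylbut-2-enoate of 19 | C/C=C(/C)C(=O)O[C@H]1C=C(C)C[C@@H]2O[Si](C(C)(C)C)(C(C)(C)C)O[C@@]3(C(C)C)CC[C@@]1(C)[C@@H]23 | intermediate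
22 | (3R,3aS,4S,8S,8aS)-3,4-dihydroxy-6,8a-dimethyl-3-(propan-2-yl)-1,2,3,3a,4,5,8,8a-octahydroazulen-8-yl (2Z)-2-methylbut-2-enoate | C/C=C(/C)C(=O)O[C@H]1C=C(C)C[C@H](O)[C@@H]2[C@]1(C)CC[C@@]2(O)C(C)C | intermediate
23 | 4-(acetyloxy)benzoyl chloride | CC(=O)Oc1ccc(cc1)C(Cl)=O | starting material
24 | (3R,3aS,4S,8S,8aS)-3-hydroxy-6,8a-dimethyl-8-{[(2Z)-2-methylbut-2-enoyl]oxy}-3-(propan-2-yl)-1,2,3,3a,4,5,8,8a-octahydroazulen-4-yl 4-(acetyloxy)benzoate | C/C=C(/C)C(=O)O[C@H]1C=C(C)C[C@H](OC(=O)c2ccc(OC(C)=O)cc2)[C@@H]2[C@]1(C)CC[C@@]2(O)C(C)C | intermediate
25 | (3R,3aS,4S,8S,8aS)-3-hydroxy-6,8a-dimethyl-8-{[(2Z)-2-methylbut-2-enoyl]oxy}-3-(propan-2-yl)-1,2,3,3a,4,5,8,8a-octahydroazulen-4-yl 4-hydroxybenzoate | C/C=C(/C)C(=O)O[C@H]1C=C(C)C[C@H](OC(=O)c2ccc(O)cc2)[C@@H]2[C@]1(C)CC[C@@]2(O)C(C)C | target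

## Step count and least certain steps

Total step count: 16. Longest linear sequence: 16 steps (1 to 25); 2, 15, 20 and 23 enter as purchased materials.

**Step 11 (key step).** The most likely failure is slow cyclopropanation of the tetrasubstituted enol ether beside the quaternary Cg. Zinc iodide could then strip the trimethylsilyl group and return the ketone, or the oxidation could give only partial ring opening. Fallback, setting out from 13 and returning at 18: Lewis-acid-promoted homologation with trimethylsilyldiazomethane (BF3·OEt2, CH2Cl2, −78 °C). The less substituted Cc should migrate in preference to the quaternary Cg, giving the alpha-silyl cycloheptanone F1. K2CO3 in MeOH removes the carbon-bound silyl group to give the saturated ring-enlarged ketone F2. Me3SiOTf/Et3N converts this into the enol ether F3, which can form only toward Cb, and Saegusa–Ito oxidation with Pd(OAc)2 in MeCN gives 18.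

**Step 5.** The alkenylchromium may add too slowly to the hindered isopropyl ketone, so that protonation of the organometallic (loss of the triflate without ring closure) takes over; facial control at Cj could also be incomplete. Fallback, setting out from 5 and returning at 8: hydrazine hydrate in EtOH gives the hydrazone F4. Iodine with tetramethylguanidine (Barton vinyl iodide synthesis) gives the iodoalkene ketal F5. Aqueous HCl in THF releases the iodo hydroxy ketone F6. tBuLi (3 equiv, Et2O, −100 °C) then forms the alkoxide, exchanges iodine for lithium, and the far more reactive alkenyllithium closes ring B to 8 under the same steric argument.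

**Step 6.** Poor facial selectivity is the risk: the isopropyl group on Cj sits on the face that borane must use, and if it outweighs the angular methyl the cis-fused isomer would form. Fallback, setting out from 8 and returning at 10: Ph2PCl/Et3N converts only the secondary Ca hydroxyl, which lies on the required face, into the diphenylphosphinite F7. Phosphinite-directed hydroboration with catecholborane and [Rh(cod)Cl]2 delivers H and B from that face, and NaOH/H2O2 gives the diphenylphosphinate F8. LiAlH4 cleaves the P–O bond to give 10.

**Step 7.** Poor site selectivity of the first silylation is the risk: attack at the Ca hydroxyl would leave an open silyl triflate or silanol instead of the bridged silylene. Fallback, setting out from 8 and returning at 11: Ac2O/pyridine acetylates the secondary Ca hydroxyl only, giving the monoacetate F9. Hydroboration with a buffered oxidative work-up (NaBO3) gives the diol acetate F10. The silylene is then closed on the only two free hydroxyls to give F11, and K2CO3 in MeOH removes the acetate to give 11.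

**Step 12.** Wrong or low facial selectivity in hydride delivery is the risk, if the conformation of the silylene-bridged cycloheptenone exposes the methyl face. Fallback, setting out from 18 and returning at 19 with no new compound: reagent-controlled Corey–Bakshi–Shibata reduction with (R)-2-methyl-CBS-oxazaborolidine and catecholborane. With the quaternary side acting as the large group, this should give the 8S alcohol.

**Step 13.** Acylation of the neopentyl alkoxide may be slow, and excess base could form the dienolate of the angelate and let the Z alkene drift to the E (tiglate) isomer. Fallback, setting out from 19 and returning at 21: DCC/DMAP esterification with 2-[bis(2,2,2-trifluoroethoxy)phosphoryl]propanoic acid (from its commercial methyl ester) gives the phosphonate ester F12. Still–Gennari olefination with acetaldehyde (KN(SiMe3)2, 18-crown-6, THF, −78 °C) then builds the Z trisubstituted alkene on the ester already in place.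

## Further compounds

F1 | step 11 | alpha-trimethylsilyl ring-enlarged ketone (7-trimethylsilyl-6,8a-dimethyl octahydroazulen-8-one with the silylene) | O=C1C([Si](C)(C)C)C(C)C[C@@H]2O[Si](C(C)(C)C)(C(C)(C)C)O[C@@]3(C(C)C)CC[C@@]1(C)[C@@H]23
F2 | step 11 | saturated ring-enlarged ketone (6,8a-dimethyl octahydroazulen-8-one with the silylene, either configuration at C6) | O=C1CC(C)C[C@@H]2O[Si](C(C)(C)C)(C(C)(C)C)O[C@@]3(C(C)C)CC[C@@]1(C)[C@@H]23
F3 | step 11 | trimethylsilyl enol ether of F2 (C7=C8) | C[Si](C)(C)OC1=CC(C)C[C@@H]2O[Si](C(C)(C)C)(C(C)(C)C)O[C@@]3(C(C)C)CC[C@@]1(C)[C@@H]23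
F4 | step 5 | hydrazone of 5 | COC1(C(C)C)CC[C@@]2(C)C(=NN)CCC[C@H]2O1
F5 | step 5 | (4aR,8aR)-5-iodo-2-methoxy-4a-methyl-2-(propan-2-yl)-3,4,4a,7,8,8a-hexahydro-2H-chromene | COC1(C(C)C)CC[C@@]2(C)C(I)=CCC[C@H]2O1
F6 | step 5 | 1-[(1R,6R)-6-hydroxy-2-iodo-1-methylcyclohex-2-en-1-yl]-4-methylpentan-3-one | CC(C)C(=O)CC[C@@]1(C)C(I)=CCC[C@H]1O
F7 | step 6 | diphenylphosphinite of the C7 hydroxyl of 8 | O([C@@H]1CCC=C2[C@]1(C)CC[C@@]2(O)C(C)C)P(c1ccccc1)c1ccccc1
F8 | step 6 | diphenylphosphinate of the C7 hydroxyl of 10 | O=P(O[C@@H]1CC[C@H](O)[C@@H]2[C@]1(C)CC[C@@]2(O)C(C)C)(c1ccccc1)c1ccccc1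
F9 | step 7 | 7-O-acetate of 8 | CC(=O)O[C@@H]1CCC=C2[C@]1(C)CC[C@@]2(O)C(C)C
F10 | step 7 | 7-O-acetate of 10 | CC(=O)O[C@@H]1CC[C@H](O)[C@@H]2[C@]1(C)CC[C@@]2(O)C(C)C
F11 | step 7 | 7-O-acetate of 11 | CC(=O)O[C@@H]1CC[C@@H]2O[Si](C(C)(C)C)(C(C)(C)C)O[C@@]3(C(C)C)CC[C@@]1(C)[C@@H]23
F0 | step 12 | none | none
F12 | step 13 | 2-[bis(2,2,2-trifluoroethoxy)phosphoryl]propanoate of 19 | CC(C(=O)O[C@H]1C=C(C)C[C@@H]2O[Si](C(C)(C)C)(C(C)(C)C)O[C@@]3(C(C)C)CC[C@@]1(C)[C@@H]23)P(=O)(OCC(F)(F)F)OCC(F)(F)F
A1 | alternative 1 | cyclopentane-fused isoxazoline ester (C=N at Cj, ring oxygen on Ce, Cg bearing methyl and the CH(OPMB)CO2Me branch) | COC(=O)[C@H](OCc1ccc(OC)cc1)[C@@]1(C)CCC2=NO[C@@H](CC(C)=C)[C@@H]21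
A2 | alternative 1 | acyclic aldoxime with the E alkene Cf=Ce and the quaternary Cg | COC(=O)[C@H](OCc1ccc(OC)cc1)[C@@](C)(CC/C=N/O)/C=C/CC(C)=C
A3 | alternative 2 | ring B cyclopentanone aldol product with Cg, Cf and Ce set | O=C1CC[C@](C)(CO[Si](C)(C)C(C)(C)C)[C@H]1[C@@H](O)CC(C)=C
A4 | alternative 2 | 3-{[(tert-butyldimethylsilyl)oxy]methyl}cyclopent-2-en-1-one | O=C1CCC(CO[Si](C)(C)C(C)(C)C)=C1
A5 | alternative 2 | 3-methylbut-3-enal | C=C(C)CC=O
A6 | alternative 3 | cis-fused bicyclo[5.3.0]decene with Ca methylene and Ce silyl enol ether | C=C1C[C@H](C)C=C(O[Si](C)(C)C(C)(C)C)[C@H]2[C@]1(C)CC[C@@]2(O[Si](CC)(CC)CC)C(C)C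
A7 | alternative 3 | tethered 1,1-disubstituted allene and 2-siloxy vinylcyclopropane (enol ether geometry and cyclopropane configuration not specified) | C=C=C(C)CC[C@@](O[Si](CC)(CC)CC)(C(C)C)C=C(O[Si](C)(C)C(C)(C)C)C1CC1C
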